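A direct plan would build ring A last. A prenylated 4-acetoxy-3-carbomethoxy-2-pyrone A1 would be heated with the ethynyl ether A2 of a MOM- and silyl-protected ring B phenol. [4+2] cycloaddition and loss of CO2 would give the benzoate A3, which would then be demethylated, deacetylated and deprotected with acid.
Its weakest points would be:
(a) the pyrone/ynol ether cycloaddition with CO2 extrusion: a terminal aryl ynol ether would have to survive about 100 °C, the pairing has no close precedent, and the regiochemistry rests only on a polarisation argument;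
(b) the seven-operation linear run to A2 (formylation, demethylation, MOM ether, dichlorovinyl ether, reduction, silylation, elimination), almost all protecting-group and redox work for a two-carbon handle;
(c) the end game: the di-ortho-substituted methyl ester of A3 would need LiI at 115 °C, and the MOM and silyl groups would need aqueous acid beside an ortho-prenylphenol and a 2,6-dioxygenated benzoic acid (chroman formation, decarboxylation).

**Retrosynthetic overview**
Ring A is the benzoic acid ring (C1 CO2H, C2 OH, C3 prenyl, C6 O-aryl); ring B is the phenoxy ring (C1 ether carbon, C2 OH, C4 CH3, C6 CH2OH).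
The key disconnection is the ether bond from O on C6 of ring A to C1 of ring B. It would be formed by a Smiles rearrangement of an aryl ester, in which the C1 carboxyl of ring A is first the tether and then the leaving group, and the C6 carbon of ring B, carried as formyl, activates C1.
The ester would be made in the same flask from the ring B phenoxide and a benzodioxinone that masks the carboxyl and O6 of ring A; its opening sets free exactly the O6 phenoxide that migrates.
Neither ring is built: both are bought as simple arenes, and the prenyl group is installed on ring A by Claisen rearrangement and cross-metathesis before the union.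
The design needs no ynol ether and no cycloaddition, reaches ring B in three operations, never makes a hindered ester that must be cleaved, and ends under hydride and palladium instead of acid.

Key step: step 8

Remark: the target has no stereocentre and its only alkene carries two identical methyl groups, so no configuration has to be set. 5-Hydroxy-2,2-dimethyl-4H-1,3-benzodioxin-4-one (the acetonide of 2,6-dihydroxybenzoic acid) is assumed to be commercially available.

Step 1
Reactants: 1 5-hydroxy-2,2-dimethyl-4H-1,3-benzodioxin-4-one
Product: 2 5-(allyloxy)-2,2-dimethyl-4H-1,3-benzodioxin-4-one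
Conditions: allyl bromide (1.3 equiv), K2CO3 (2 equiv), DMF, 50 °C
Reagents that add atoms: allyl bromide, C=CCBr
Why: Williamson O-alkylation of the phenol, in which carbonate in DMF overcomes the hydrogen bond to the lactone carbonyl and leaves the acetonide untouched.

Step 2
Reactants: 2 5-(allyloxy)-2,2-dimethyl-4H-1,3-benzodioxin-4-one
Product: 3 6-allyl-5-hydroxy-2,2-dimethyl-4H-1,3-benzodioxin-4-one
Conditions: PhNEt2, 185 °C, sealed tube, Ar
Reagents that add atoms: none
Why: The aromatic Claisen rearrangement ([3,3]-sigmatropic shift) can deliver the allyl group only to C6, because the other ortho position is the ring-fusion carbon, and tautomerisation restores the hydrogen-bonded phenol.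

Step 3
Reactants: 3 6-allyl-5-hydroxy-2,2-dimethyl-4H-1,3-benzodioxin-4-one
Product: 4 5-hydroxy-2,2-dimethyl-6-(3-methylbut-2-enyl)-4H-1,3-benzodioxin-4-one
Conditions: 2-methyl-2-butene (20 equiv), second-generation Grubbs catalyst (H2IMes)(PCy3)Cl2Ru=CHPh (3 mol %), CH2Cl2, 40 °C
Reagents that add atoms: 2-methyl-2-butene, CC=C(C)C
Why: Olefin cross-metathesis of a terminal allylarene with excess 2-methyl-2-butene exchanges the CH2 terminus for C(CH3)2 with loss of propene, the standard allyl-to-prenyl conversion, which tolerates a chelated phenol.

Step 4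
Reactants: 4 5-hydroxy-2,2-dimethyl-6-(3-methylbut-2-enyl)-4H-1,3-benzodioxin-4-one
Product: 5 5-(allyloxy)-2,2-dimethyl-6-(3-methylbut-2-enyl)-4H-1,3-benzodioxin-4-one
Conditions: allyl bromide (1.5 equiv), K2CO3 (2 equiv), DMF, 60 °C
Reagents that add atoms: allyl bromide, C=CCBr
Why: Williamson O-alkylation caps the ring A oxygen next to the prenyl group, the one that must stay out of the Smiles step, with a group that is later removed by palladium without acid or hydrogen.

Step 5
Reactants: 6 creosol (2-methoxy-4-methylphenol)
Product: 7 2-hydroxy-3-methoxy-5-methylbenzaldehyde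
Conditions: (CH2O)n, MgCl2, Et3N, MeCN, reflux; 1 M HCl
Reagents that add atoms: paraformaldehyde (formaldehyde), C=O
Why: The magnesium-mediated ortho-formylation of phenols (Casnati–Skattebøl reaction) can reach only C6, because the other ortho position carries the methoxy group and the para position the methyl group.

Step 6
Reactants: 7 2-hydroxy-3-methoxy-5-methylbenzaldehyde
Product: 8 2,3-dihydroxy-5-methylbenzaldehyde
Conditions: BBr3 (2.5 equiv), CH2Cl2, −78 °C to rt; H2O
Reagents that add atoms: none
Why: Lewis-acid cleavage of the aryl methyl ether by BBr3 is standard for ortho-vanillin-type aldehydes, and the aldehyde is recovered from its boron chelate on hydrolysis.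

Step 7
Reactants: 8 2,3-dihydroxy-5-methylbenzaldehyde
Product: 9 3-(allyloxy)-2-hydroxy-5-methylbenzaldehyde
Conditions: NaH (2.2 equiv), DMSO, rt; allyl bromide (1.0 equiv); 1 M HCl
Reagents that add atoms: allyl bromide, C=CCBr
Why: Williamson alkylation of the dianion should occur at the more basic 3-phenoxide, because the 2-phenoxide is conjugated with and chelated to the formyl group, the known selectivity of 2,3-dihydroxybenzaldehyde dianions.

Step 8
Reactants: 5 5-(allyloxy)-2,2-dimethyl-6-(3-methylbut-2-enyl)-4H-1,3-benzodioxin-4-one; 9 3-(allyloxy)-2-hydroxy-5-methylbenzaldehyde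
Product: 12 2-(allyloxy)-6-[2-(allyloxy)-6-formyl-4-methylphenoxy]-3-(3-methylbut-2-enyl)benzoic acid, via potassium depside phenoxide 10 (not isolated), via spiro Meisenheimer adduct 11 (not isolated)
Conditions: 9 (1.05 equiv), KOt-Bu (1.05 equiv), THF, 0 °C, then evaporated; 5 (1.0 equiv), DMSO (0.2 M), 4 Å MS, 85 °C, slow Ar sweep; cold 1 M HCl to pH 3
Reagents that add atoms: none
Why: Proposed new method: the potassium phenoxide of 9 should add to the lactone carbonyl of 5 and the tetrahedral intermediate should collapse with loss of acetone to aryl ester 10, which carries the ring A phenoxide on C6; this phenoxide then attacks the ester-bearing carbon C1 of ring B (Smiles rearrangement, an intramolecular SNAr) to give σ-adduct 11, whose charge is taken up by the ortho formyl group, and 11 opens by expulsion of the carboxylate, the better leaving group, to give the diaryl ether as its potassium carboxylate. The closest known reactions are the opening of 2,2-dimethylbenzodioxinones by alkoxides to salicylate esters and the base-induced Smiles rearrangement of depsides (aryl salicylates) to 2-aryloxybenzoic acids; what has not been shown is their combination in one flask with a phenoxide as the acyl acceptor. No ring of the product is closed, only the transient six-membered dioxinone ring of 11 (6-exo ipso attack), and no stereocentre is formed, since the spiro carbon of racemic 11 becomes sp2 again. The step needs site selectivity on both rings: on ring A it is secured because the oxygen next to the prenyl group is allylated, so only O6 can migrate, and on ring B because the nucleofuge sits on C1 and C1 is ortho to the formyl acceptor. The sequence is driven by loss of acetone (swept out, which also keeps it from an aldol reaction with the aldehyde) and by the exchange of a phenoxide for a carboxylate, and it replaces an intermolecular SNAr of a hindered phenol and any later cleavage of a hindered benzoate ester.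

Step 9
Reactants: 12 2-(allyloxy)-6-[2-(allyloxy)-6-formyl-4-methylphenoxy]-3-(3-methylbut-2-enyl)benzoic acid
Product: 14 2-hydroxy-6-[2-hydroxy-6-(hydroxymethyl)-4-methylphenoxy]-3-(3-methylbut-2-enyl)benzoic acid (CNP0140656.0), via bis(allyl ether) benzyl alcohol 13 (not isolated)
Conditions: NaBH4 (4 equiv), THF–MeOH (10:1), 0 °C; then Pd(PPh3)4 (5 mol %), rt; pH 4 phosphate buffer
Reagents that add atoms: none
Why: Borohydride first reduces the aldehyde, then zerovalent palladium ionises each aryl allyl ether to a π-allyl complex that hydride reduces to propene (palladium-catalysed reductive deallylation), so the ortho-prenylphenol and the salicylic acid never meet acid.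

**Compound list**
1 | 5-hydroxy-2,2-dimethyl-4H-1,3-benzodioxin-4-one | CC1(C)OC(=O)c2c(O)cccc2O1 | starting material
2 | 5-(allyloxy)-2,2-dimethyl-4H-1,3-benzodioxin-4-one | C=CCOc1cccc2OC(C)(C)OC(=O)c12 | intermediate
3 | 6-allyl-5-hydroxy-2,2-dimethyl-4H-1,3-benzodioxin-4-one | C=CCc1ccc2OC(C)(C)OC(=O)c2c1O | intermediate
4 | 5-hydroxy-2,2-dimethyl-6-(3-methylbut-2-enyl)-4H-1,3-benzodioxin-4-one | CC(C)=CCc1ccc2OC(C)(C)OC(=O)c2c1O | intermediate
5 | 5-(allyloxy)-2,2-dimethyl-6-(3-methylbut-2-enyl)-4H-1,3-benzodioxin-4-one | C=CCOc1c(CC=C(C)C)ccc2OC(C)(C)OC(=O)c12 | intermediate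
6 | creosol (2-methoxy-4-methylphenol) | COc1cc(C)ccc1O | starting material
7 | 2-hydroxy-3-methoxy-5-methylbenzaldehyde | COc1cc(C)cc(C=O)c1O | intermediate
8 | 2,3-dihydroxy-5-methylbenzaldehyde | Cc1cc(O)c(O)c(C=O)c1 | intermediate
9 | 3-(allyloxy)-2-hydroxy-5-methylbenzaldehyde | C=CCOc1cc(C)cc(C=O)c1O | intermediate
10 | potassium phenoxide of 2-(allyloxy)-6-formyl-4-methylphenyl 2-(allyloxy)-6-hydroxy-3-(3-methylbut-2-enyl)benzoate | C=CCOc1cc(C)cc(C=O)c1OC(=O)c1c([O-])ccc(CC=C(C)C)c1OCC=C.[K+] | intermediate (not isolated)
11 | potassium salt of the spiro σ-adduct 2',5-bis(allyloxy)-4'-methyl-6-(3-methylbut-2-enyl)-6'-(oxidomethylidene)spiro[1,3-benzodioxine-2,1'-cyclohexa-2',4'-dien]-4-one (racemic) | [O-]C=C1C=C(C)C=C(OCC=C)C12OC(=O)c3c(OCC=C)c(CC=C(C)C)ccc3O2.[K+] | intermediate (not isolated)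
12 | 2-(allyloxy)-6-[2-(allyloxy)-6-formyl-4-methylphenoxy]-3-(3-methylbut-2-enyl)benzoic acid | C=CCOc1cc(C)cc(C=O)c1Oc1ccc(CC=C(C)C)c(OCC=C)c1C(=O)O | intermediate
13 | 2-(allyloxy)-6-[2-(allyloxy)-6-(hydroxymethyl)-4-methylphenoxy]-3-(3-methylbut-2-enyl)benzoic acid | C=CCOc1cc(C)cc(CO)c1Oc1ccc(CC=C(C)C)c(OCC=C)c1C(=O)O | intermediate (not isolated)
14 | 2-hydroxy-6-[2-hydroxy-6-(hydroxymethyl)-4-methylphenoxy]-3-(3-methylbut-2-enyl)benzoic acid | CC(C)=CCc1ccc(Oc2c(O)cc(C)cc2CO)c(C(=O)O)c1O | target

Total step count: 9. Longest linear sequence: 6 steps (1 → 2 → 3 → 4 → 5 → 12 → 14); the ring B arm takes 3 steps before the union.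

**Steps most likely to fail**

Step 8. The phenoxide transacylation may be slow or reversible at the hindered, electron-rich lactone carbonyl, traces of water may open the dioxinone instead, and the ipso attack on a ring activated by a single formyl group may stall at the ester stage. The fallback uses known chemistry, sets out from 5 and 9, and makes and isolates the ester by a conventional condensation before the Smiles step. Saponification of 5 (KOH, aqueous DMSO, 60 °C) would give 2-(allyloxy)-6-hydroxy-3-(3-methylbut-2-enyl)benzoic acid F1. Carbodiimide condensation of F1 with 9 (dicyclohexylcarbodiimide, toluene, rt, the usual depside coupling) would give 2-(allyloxy)-6-formyl-4-methylphenyl 2-(allyloxy)-6-hydroxy-3-(3-methylbut-2-enyl)benzoate F2. Treatment of F2 with K2CO3 in dry DMSO, the known conditions for the depside-to-diaryl-ether Smiles rearrangement, would return to the route at 12.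

Step 2. At the temperature the allyl ether needs, the acetonide may lose acetone by cycloreversion to a ketene, and the material may decompose before the sigmatropic shift is complete. The fallback sets out from 1 and uses a tertiary ether that rearranges near 110 °C and gives the prenyl group directly. Copper-catalysed O-alkylation of 1 with 3-chloro-3-methylbut-1-yne (CuCl2 cat., DBU, MeCN) would give 2,2-dimethyl-5-(2-methylbut-3-yn-2-yloxy)-4H-1,3-benzodioxin-4-one F3. Semi-hydrogenation (H2, Lindlar catalyst, which is Pd on CaCO3 poisoned with Pb(OAc)2, quinoline) would give 2,2-dimethyl-5-(2-methylbut-3-en-2-yloxy)-4H-1,3-benzodioxin-4-one F4. Claisen rearrangement of F4 in toluene at 110 °C would come back to the route at 4, so that 3 and the metathesis are bypassed.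

Step 9. With hydride and palladium in one flask, colloidal palladium or palladium hydride may saturate the prenyl double bond, and the hindered allyl ether on ring A may be cleaved incompletely. The fallback sets out from 12 and keeps the two reagents apart by deprotecting before reducing. Allyl transfer to an amine (Pd(PPh3)4 cat., morpholine, THF, rt, no hydride present) would give 6-(2-formyl-6-hydroxy-4-methylphenoxy)-2-hydroxy-3-(3-methylbut-2-enyl)benzoic acid F5. Reduction of F5 with NaBH4 in MeOH at 0 °C would arrive at 14.

**Further compounds**
F1 | step 8 | 2-(allyloxy)-6-hydroxy-3-(3-methylbut-2-enyl)benzoic acid | C=CCOc1c(CC=C(C)C)ccc(O)c1C(=O)O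
F2 | step 8 | 2-(allyloxy)-6-formyl-4-methylphenyl 2-(allyloxy)-6-hydroxy-3-(3-methylbut-2-enyl)benzoate | C=CCOc1cc(C)cc(C=O)c1OC(=O)c1c(O)ccc(CC=C(C)C)c1OCC=C
F3 | step 2 | 2,2-dimethyl-5-(2-methylbut-3-yn-2-yloxy)-4H-1,3-benzodioxin-4-one | CC1(C)OC(=O)c2c(OC(C)(C)C#C)cccc2O1
F4 | step 2 | 2,2-dimethyl-5-(2-methylbut-3-en-2-yloxy)-4H-1,3-benzodioxin-4-one | CC1(C)OC(=O)c2c(OC(C)(C)C=C)cccc2O1
F5 | step 9 | 6-(2-formyl-6-hydroxy-4-methylphenoxy)-2-hydroxy-3-(3-methylbut-2-enyl)benzoic acid | CC(C)=CCc1ccc(Oc2c(O)cc(C)cc2C=O)c(C(=O)O)c1O
A1 | direct plan | methyl 4-acetoxy-5-(3-methylbut-2-enyl)-2-oxo-2H-pyran-3-carboxylate | COC(=O)C1=C(OC(C)=O)C(CC=C(C)C)=COC1=O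
A2 | direct plan | tert-butyl[[2-(ethynyloxy)-3-(methoxymethoxy)-5-methylphenyl]methoxy]dimethylsilane | COCOc1cc(C)cc(CO[Si](C)(C)C(C)(C)C)c1OC#C
A3 | direct plan | methyl 2-acetoxy-6-[2-[(tert-butyldimethylsilyl)oxymethyl]-6-(methoxymethoxy)-4-methylphenoxy]-3-(3-methylbut-2-enyl)benzoate | CC(C)=CCc1ccc(Oc2c(OCOC)cc(C)cc2CO[Si](C)(C)C(C)(C)C)c(C(=O)OC)c1OC(C)=O
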